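**Plan**

1. Retrosynthesis: the C6 acetate, C14=C15 and C12=C13 (two Wittig reactions) and C8=C17 (ketone methylenation) go first. Ring B is then cut at C6–C7: the oxygen-bearing C6 and C8 stand 1,3 to each other through C7, a masked β-hydroxy ketone (aldol) pattern, so a 7-oxa ring B with an exocyclic enol ether at C8 and a methyl acetal at C6 can stand in for the carbocycle.
2. Behind that, C7–C8 is cut (lactone methylenation), then C9–C11 (ethylene oxide) and C8–C9 (one-carbon homologation). Ring A with C4, C5 and C10 is traced to dehydroabietic acid by excising its arene and two further carbons of the old ring B.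
3. Abietane C4, C10, C18, C9, C19 and C20 become labdane C10, C4, C9, C18, C20 and C19. This exchange of roles gives the ent-labdane ring A without touching a stereocentre (abietane numbering for 1–12, labdane numbering from 13 on).
4. Forward order: homologation and lactone annulation on the intact abietane, arene excision and chain shortening to a monocyclic ring A, closure of the oxa ring B as a lactone acetal (step 12), carbocyclic ring B in the key step, then C17, the diene and the acetate.
5. Stereochemistry: C4, C5 and C10 are inherited. C9 comes from kinetic protonation of a lactone enolate on the face opposite the axial C20 methyl. C6 comes from the chair aldol of the key step (hydroxyl equatorial, away from the syn-axial C19 and C20 methyls). 12E comes from a stabilised ylide.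

Key step: step 15

Remark: in the key-step substrate the acetal methoxy group is placed equatorial (an axial one would be syn-axial to both angular methyls; the centre disappears in step 15), the primary alcohol is carried as a TBDPS ether because it must survive the acidic acetalisation of step 12, and compounds 11–23 are mixtures of epimers at the later C9.

**Step 1**
Reactants: 1 dehydroabietic acid
Product: 2 dehydroabietinol
Conditions: LiAlH4, THF, 0 °C to reflux
Reagents that add atoms: none
Why: Hydride reduction of the hindered equatorial carboxylic acid to the neopentyl alcohol is routine for resin acids and touches no stereocentre.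

**Step 2**
Reactants: 2 dehydroabietinol
Product: 3 dehydroabietinal
Conditions: Dess–Martin periodinane, CH2Cl2, rt
Reagents that add atoms: none
Why: Dess–Martin oxidation stops at the aldehyde, which has no α-hydrogen and so cannot enolise or epimerise.

**Step 3**
Reactants: 3 dehydroabietinal; 4 (methoxymethyl)triphenylphosphonium chloride
Product: 6 18-(methoxymethylidene)abieta-8,11,13-triene (E/Z mixture), via (methoxymethylidene)triphenylphosphorane 5 (not isolated)
Conditions: 4, KOtBu, THF, 0 °C; then 3, 0 °C to rt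
Reagents that add atoms: none
Why: Wittig methoxymethylenation with the reactive unstabilised ylide is reliable on neopentyl, non-enolisable aldehydes, and the alkene geometry is lost on hydrolysis.

**Step 4**
Reactants: 6 18-(methoxymethylidene)abieta-8,11,13-triene
Product: 7 2-(18-norabieta-8,11,13-trien-4-yl)acetaldehyde
Conditions: 2 M HCl, THF, rt
Reagents that add atoms: water, O
Why: Acid hydrolysis of the enol ether releases the one-carbon homologated aldehyde, whose carbonyl carbon is the later C8.

**Step 5**
Reactants: 7 2-(18-norabieta-8,11,13-trien-4-yl)acetaldehyde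
Product: 8 2-(18-norabieta-8,11,13-trien-4-yl)acetic acid
Conditions: NaClO2, NaH2PO4, 2-methyl-2-butene, tBuOH/H2O, rt
Reagents that add atoms: sodium chlorite, [Na+].[O-]Cl=O
Why: Pinnick oxidation takes the aldehyde to the acid and leaves the benzylic positions alone.

**Step 6**
Reactants: 8 2-(18-norabieta-8,11,13-trien-4-yl)acetic acid; 9 ethylene oxide
Product: 12 3-(18-norabieta-8,11,13-trien-4-yl)oxolan-2-one (epimers at the lactone α-carbon), via dilithium enediolate 10 (not isolated), via hydroxy acid 11 (not isolated)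
Conditions: LDA (2.3 equiv), THF, 0 °C to rt; 9 (3 equiv), 0 °C to rt; then 2 M HCl, rt
Reagents that add atoms: none
Why: α-Alkylation of a carboxylic acid dianion with an epoxide followed by acid lactonisation is a standard γ-butyrolactone synthesis; the lactone brings in C11 and C12 and masks both the C8 carboxyl and the C12 hydroxyl for the next four steps.

**Step 7**
Reactants: 12 3-(18-norabieta-8,11,13-trien-4-yl)oxolan-2-one
Product: 13 2-(2-carboxyethyl)-1,3-dimethyl-3-(2-oxooxolan-3-yl)cyclohexane-1-carboxylic acid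
Conditions: RuCl3 (5 mol%), NaIO4 (20 equiv), CCl4/MeCN/H2O, rt
Reagents that add atoms: sodium periodate, [Na+].[O-]I(=O)(=O)=O; water, O
Why: RuO4 generated in situ degrades the trialkylbenzene ring down to the two carboxyl carbons that stay on sp3 carbon (arene-to-carboxylic-acid oxidation), so abietane C9 becomes the future C18 acid on the quaternary carbon and abietane C8 ends a three-carbon acid chain on C5, while the lactone and the quaternary centres are inert.

**Step 8**
Reactants: 13 2-(2-carboxyethyl)-1,3-dimethyl-3-(2-oxooxolan-3-yl)cyclohexane-1-carboxylic acid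
Product: 14 methyl 2-(3-methoxy-3-oxopropyl)-1,3-dimethyl-3-(2-oxooxolan-3-yl)cyclohexane-1-carboxylate
Conditions: MeI, K2CO3, DMF, rt
Reagents that add atoms: iodomethane, CI
Why: O-Alkylation of the carboxylates esterifies the hindered tertiary acid as well, which an acid-catalysed esterification would not do.

**Step 9**
Reactants: 14 methyl 2-(3-methoxy-3-oxopropyl)-1,3-dimethyl-3-(2-oxooxolan-3-yl)cyclohexane-1-carboxylate
Product: 16 3-[2-(methoxycarbonyl)-2,6-dimethyl-6-(2-oxooxolan-3-yl)cyclohexyl]propanoic acid, via dilithium hydroxy dicarboxylate 15 (not isolated)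
Conditions: LiOH (3 equiv), THF/H2O, 0 °C to rt; then 1 M HCl to pH 2, rt
Reagents that add atoms: lithium hydroxide, [Li+].[OH-]
Why: Saponification distinguishes the unhindered primary ester from the α-quaternary C18 ester, and the opened butyrolactone closes again on acidification, so only the chain acid is left free.

**Step 10**
Reactants: 16 3-[2-(methoxycarbonyl)-2,6-dimethyl-6-(2-oxooxolan-3-yl)cyclohexyl]propanoic acid
Product: 17 methyl 2-ethenyl-1,3-dimethyl-3-(2-oxooxolan-3-yl)cyclohexane-1-carboxylate
Conditions: Pb(OAc)4 (1.5 equiv), Cu(OAc)2 (0.2 equiv), pyridine, benzene, 80 °C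
Reagents that add atoms: none
Why: In the Kochi oxidative decarboxylation the primary radical released from the lead carboxylate is oxidised by Cu(OAc)2 to the terminal alkene, which removes abietane C8 and leaves C6=C7 as a latent C6 aldehyde.

**Step 11**
Reactants: 17 methyl 2-ethenyl-1,3-dimethyl-3-(2-oxooxolan-3-yl)cyclohexane-1-carboxylate
Product: 20 4-(tert-butyldiphenylsilyloxy)-2-[2-ethenyl-3-(methoxycarbonyl)-1,3-dimethylcyclohexyl]butanoic acid, via lithium hydroxy carboxylate 18 (not isolated), via silyl ester 19 (not isolated)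
Conditions: LiOH, THF/H2O, rt; evaporate; TBDPSCl (2.5 equiv), imidazole, DMF, rt; then K2CO3, MeOH/THF/H2O, rt; NaH2PO4 to pH 5
Reagents that add atoms: lithium hydroxide, [Li+].[OH-]; tert-butyldiphenylsilyl chloride, CC(C)(C)[Si](Cl)(c1ccccc1)c1ccccc1
Why: Lactone opening, bis-silylation and selective hydrolysis of the silyl ester is a standard way to free a lactone carboxyl while capping the hydroxyl so that it cannot lactonise again; the hindered C18 ester survives.

**Step 12**
Reactants: 20 4-(tert-butyldiphenylsilyloxy)-2-[2-ethenyl-3-(methoxycarbonyl)-1,3-dimethylcyclohexyl]butanoic acid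
Product: 23 methyl ent-12-(tert-butyldiphenylsilyloxy)-6-methoxy-8-oxo-7-oxa-13,14,15,16,17-pentanorlabdan-18-oate (C9 epimers), via ozonide 21 (not isolated), via hydroxylactone 22 (not isolated)
Conditions: O3, CH2Cl2, −78 °C; PPh3, −78 °C to rt; then MeOH (5 equiv), CSA (cat.), 4 Å MS, CH2Cl2, rt
Reagents that add atoms: ozone, [O-][O+]=O; methanol, CO
Why: Ozonolysis of the vinyl group gives the C6 aldehyde, which closes onto the C8 acid as the six-membered hydroxylactone (pseudo-acid, trans-fused oxa ring B), and acid-catalysed exchange with methanol gives the pseudo-ester with the methoxy group equatorial, faster than esterification of the hindered acid.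

**Step 13**
Reactants: 23 methyl ent-12-(tert-butyldiphenylsilyloxy)-6-methoxy-8-oxo-7-oxa-13,14,15,16,17-pentanorlabdan-18-oate (C9 epimers)
Product: 25 methyl ent-12-(tert-butyldiphenylsilyloxy)-6-methoxy-8-oxo-7-oxa-13,14,15,16,17-pentanorlabdan-18-oate (single C9 epimer), via lithium enolate 24 (not isolated)
Conditions: LDA (1.3 equiv), THF, −78 °C; then 2,6-di-tert-butyl-4-methylphenol (3 equiv), THF, −78 °C; aq. NH4Cl
Reagents that add atoms: none
Why: Both epimers give the same lactone enolate, and kinetic protonation should come axially from the face opposite the axial C20 methyl, which places H9 axial and the side chain equatorial as in the target (deprotonation and kinetic reprotonation of a lactone enolate).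

**Step 14**
Reactants: 25 methyl ent-12-(tert-butyldiphenylsilyloxy)-6-methoxy-8-oxo-7-oxa-13,14,15,16,17-pentanorlabdan-18-oate
Product: 26 methyl ent-12-(tert-butyldiphenylsilyloxy)-6-methoxy-8-methylidene-7-oxa-13,14,15,16,17-pentanorlabdan-18-oate
Conditions: Cp2TiMe2 (2.5 equiv), toluene, 70 °C, dark; chromatography on Et3N-deactivated silica
Reagents that add atoms: dimethyltitanocene, C[Ti](C)(C1C=CC=C1)C1C=CC=C1
Why: Petasis methylenation converts the lactone carbonyl into the exocyclic enol ether under non-basic conditions, as known for lactones and for anomeric esters, and the α-quaternary C18 methyl ester is too hindered to compete.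

**Step 15**
Reactants: 26 methyl ent-12-(tert-butyldiphenylsilyloxy)-6-methoxy-8-methylidene-7-oxa-13,14,15,16,17-pentanorlabdan-18-oate
Product: 28 methyl ent-12-(tert-butyldiphenylsilyloxy)-6α-hydroxy-8-oxo-13,14,15,16,17-pentanorlabdan-18-oate, via mercurated keto aldehyde 27 (not isolated)
Conditions: Hg(OCOCF3)2 (5 mol%), acetone/H2O 4:1, rt
Reagents that add atoms: water, O
Why: Hg(OCOCF3)2 (divalent mercury) adds to the terminal carbon of the exocyclic enol ether (the later C7) while water adds to C8; the hemiketal collapses, the former ring oxygen stays on C6 as a hemiacetal that loses methanol, and the C6 aldehyde is attacked by the C7 mercury enolate equivalent of the C8 methyl ketone, protodemercuration returning the catalyst. The closest known reaction is the Ferrier carbocyclization of 6-deoxyhex-5-enopyranosides (2-methylidene-tetrahydropyran acetals) to β-hydroxy cyclohexanones with catalytic mercury salts. Ring B closes by a 6-(enolexo)-exo-trig aldol that forms the C6–C7 bond. The new C6 carbinol centre is controlled by the chair transition state fused trans to ring A: the aldehyde oxygen sits equatorial because the axial position is syn to both the C19 and C20 methyls, and the reversibility of the aldol works in the same direction, while C5, C9 and C10 are carried over unchanged. The step needs chemoselective activation of the enol ether and a neutral medium so that the β-hydroxy ketone neither dehydrates nor epimerises at C9: the substrate has no other alkene, only C7 can reach the aldehyde through a six-membered ring, and the silyl ether and the esters are inert to a catalytic mercury salt in aqueous acetone.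

**Step 16**
Reactants: 28 methyl ent-12-(tert-butyldiphenylsilyloxy)-6α-hydroxy-8-oxo-13,14,15,16,17-pentanorlabdan-18-oate
Product: 29 methyl ent-12-(tert-butyldiphenylsilyloxy)-8-oxo-6α-(triethylsilyloxy)-13,14,15,16,17-pentanorlabdan-18-oate
Conditions: TESOTf, 2,6-lutidine, CH2Cl2, −78 °C
Reagents that add atoms: triethylsilyl trifluoromethanesulfonate, CC[Si](CC)(CC)OS(=O)(=O)C(F)(F)F
Why: Silylation with a silyl triflate and a hindered pyridine caps the β-hydroxyl without enolising the ketone and so guards against retro-aldol and elimination in the methylenation.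

**Step 17**
Reactants: 29 methyl ent-12-(tert-butyldiphenylsilyloxy)-8-oxo-6α-(triethylsilyloxy)-13,14,15,16,17-pentanorlabdan-18-oate
Product: 30 methyl ent-12-(tert-butyldiphenylsilyloxy)-6α-(triethylsilyloxy)-13,14,15,16-tetranorlabd-8(17)-en-18-oate
Conditions: Zn, CH2Br2, TiCl4, THF/CH2Cl2, 0 °C to rt; aq. NaHCO3
Reagents that add atoms: dibromomethane, BrCBr
Why: The Takai–Lombardo reagent methylenates hindered, enolisable ketones under non-basic conditions, so C9 should not epimerise, the β-silyloxy group should not eliminate and the esters stay untouched.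

**Step 18**
Reactants: 30 methyl ent-12-(tert-butyldiphenylsilyloxy)-6α-(triethylsilyloxy)-13,14,15,16-tetranorlabd-8(17)-en-18-oate
Product: 31 methyl ent-6α,12-dihydroxy-13,14,15,16-tetranorlabd-8(17)-en-18-oate
Conditions: HF·pyridine, pyridine, THF, 0 °C to rt
Reagents that add atoms: none
Why: Buffered hydrogen fluoride removes both silyl ethers without generating an alkoxide that could attack the nearby C18 ester, and the exocyclic alkene tolerates it.

**Step 19**
Reactants: 31 methyl ent-6α,12-dihydroxy-13,14,15,16-tetranorlabd-8(17)-en-18-oate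
Product: 32 methyl ent-6α-hydroxy-12-oxo-13,14,15,16-tetranorlabd-8(17)-en-18-oate
Conditions: TEMPO (10 mol%), PhI(OAc)2, CH2Cl2, rt
Reagents that add atoms: none
Why: The oxoammonium oxidation selects the primary C12 alcohol over the hindered secondary C6 alcohol and stops at the aldehyde.

**Step 20**
Reactants: 32 methyl ent-6α-hydroxy-12-oxo-13,14,15,16-tetranorlabd-8(17)-en-18-oate; 33 2-(triphenylphosphoranylidene)propanal
Product: 34 methyl ent-6α-hydroxy-14-oxo-15-norlabda-8(17),12E-dien-18-oate
Conditions: toluene, 90 °C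
Reagents that add atoms: none
Why: The Wittig reaction of a stabilised formyl ylide with an aliphatic aldehyde gives the (E)-2-methyl-2-enal and brings in C13, C14 and C16 with the 12E geometry.

**Step 21**
Reactants: 34 methyl ent-6α-hydroxy-14-oxo-15-norlabda-8(17),12E-dien-18-oate
Product: 35 methyl ent-6α-acetoxy-14-oxo-15-norlabda-8(17),12E-dien-18-oate
Conditions: Ac2O, pyridine, DMAP (cat.), CH2Cl2, rt
Reagents that add atoms: acetic anhydride, CC(=O)OC(C)=O
Why: DMAP-catalysed acetylation of the equatorial secondary alcohol is straightforward now that no β-carbonyl remains to invite elimination.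

**Step 22**
Reactants: 35 methyl ent-6α-acetoxy-14-oxo-15-norlabda-8(17),12E-dien-18-oate; 36 methyltriphenylphosphonium bromide
Product: 38 methyl ent-6α-acetoxylabda-8(17),12E,14-trien-18-oate, via methylidenetriphenylphosphorane 37 (not isolated)
Conditions: 36, KHMDS, THF, 0 °C; then 35 (ylide 1.2 equiv), −78 °C to 0 °C
Reagents that add atoms: none
Why: Wittig methylenation of the enal is much faster at low temperature than attack of the ylide on the acetate or the hindered ester, and it completes the diene without touching the 12E alkene.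

**Compound list**

1 | dehydroabietic acid (abieta-8,11,13-trien-18-oic acid) | CC(C)C1=CC2=C(C=C1)[C@]3(CCC[C@@]([C@@H]3CC2)(C)C(=O)O)C | starting material
2 | dehydroabietinol (abieta-8,11,13-trien-18-ol) | CC(C)C1=CC2=C(C=C1)[C@]3(CCC[C@@]([C@@H]3CC2)(C)CO)C | intermediate
3 | dehydroabietinal (abieta-8,11,13-trien-18-al) | CC(C)C1=CC2=C(C=C1)[C@]3(CCC[C@@]([C@@H]3CC2)(C)C=O)C | intermediate
4 | (methoxymethyl)triphenylphosphonium chloride | COC[P+](c1ccccc1)(c1ccccc1)c1ccccc1.[Cl-] | starting material
5 | (methoxymethylidene)triphenylphosphorane | COC=P(c1ccccc1)(c1ccccc1)c1ccccc1 | intermediate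
6 | 18-(methoxymethylidene)abieta-8,11,13-triene (enol ether, E/Z mixture) | CC(C)C1=CC2=C(C=C1)[C@]3(CCC[C@@]([C@@H]3CC2)(C)C=COC)C | intermediate
7 | 2-(18-norabieta-8,11,13-trien-4-yl)acetaldehyde | CC(C)C1=CC2=C(C=C1)[C@]3(CCC[C@@]([C@@H]3CC2)(C)CC=O)C | intermediate
8 | 2-(18-norabieta-8,11,13-trien-4-yl)acetic acid | CC(C)C1=CC2=C(C=C1)[C@]3(CCC[C@@]([C@@H]3CC2)(C)CC(=O)O)C | intermediate
9 | ethylene oxide (oxirane) | C1CO1 | starting material
10 | dilithium enediolate of acid 8 | CC(C)C1=CC2=C(C=C1)[C@]3(CCC[C@@]([C@@H]3CC2)(C)C=C([O-])[O-])C.[Li+].[Li+] | intermediate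
11 | 4-hydroxy-2-(18-norabieta-8,11,13-trien-4-yl)butanoic acid (C2 epimers) | CC(C)C1=CC2=C(C=C1)[C@]3(CCC[C@@]([C@@H]3CC2)(C)C(CCO)C(=O)O)C | intermediate
12 | 3-(18-norabieta-8,11,13-trien-4-yl)oxolan-2-one (epimers at the lactone α-carbon, the later C9) | CC(C)C1=CC2=C(C=C1)[C@]3(CCC[C@@]([C@@H]3CC2)(C)C4CCOC4=O)C | intermediate
13 | 2-(2-carboxyethyl)-1,3-dimethyl-3-(2-oxooxolan-3-yl)cyclohexane-1-carboxylic acid (both methyls and the C2 chain on one face, carboxyl and lactone on the other; C9 epimers) | O=C1OCCC1[C@]2(C)CCC[C@](C)(C(=O)O)[C@H]2CCC(=O)O | intermediate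
14 | methyl 2-(3-methoxy-3-oxopropyl)-1,3-dimethyl-3-(2-oxooxolan-3-yl)cyclohexane-1-carboxylate (ring configuration as in 13; C9 epimers) | O=C1OCCC1[C@]2(C)CCC[C@](C)(C(=O)OC)[C@H]2CCC(=O)OC | intermediate
15 | dilithium salt of the ring-opened hydroxy diacid from 14 | [Li+].[Li+].[O-]C(=O)C(CCO)[C@]1(C)CCC[C@](C)(C(=O)OC)[C@H]1CCC([O-])=O | intermediate
16 | 3-[2-(methoxycarbonyl)-2,6-dimethyl-6-(2-oxooxolan-3-yl)cyclohexyl]propanoic acid (ring configuration as in 13; C9 epimers) | O=C1OCCC1[C@]2(C)CCC[C@](C)(C(=O)OC)[C@H]2CCC(=O)O | intermediate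
17 | methyl 2-ethenyl-1,3-dimethyl-3-(2-oxooxolan-3-yl)cyclohexane-1-carboxylate (ring configuration as in 13; C9 epimers) | O=C1OCCC1[C@]2(C)CCC[C@](C)(C(=O)OC)[C@H]2C=C | intermediate
18 | lithium 2-[2-ethenyl-3-(methoxycarbonyl)-1,3-dimethylcyclohexyl]-4-hydroxybutanoate | [Li+].[O-]C(=O)C(CCO)[C@]1(C)CCC[C@](C)(C(=O)OC)[C@H]1C=C | intermediate
19 | tert-butyldiphenylsilyl 4-(tert-butyldiphenylsilyloxy)-2-[2-ethenyl-3-(methoxycarbonyl)-1,3-dimethylcyclohexyl]butanoate | CC(C)(C)[Si](c1ccccc1)(c1ccccc1)OCCC(C(=O)O[Si](c1ccccc1)(c1ccccc1)C(C)(C)C)[C@]2(C)CCC[C@](C)(C(=O)OC)[C@H]2C=C | intermediate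
20 | 4-(tert-butyldiphenylsilyloxy)-2-[2-ethenyl-3-(methoxycarbonyl)-1,3-dimethylcyclohexyl]butanoic acid (ring configuration as in 13; C9 epimers) | CC(C)(C)[Si](c1ccccc1)(c1ccccc1)OCCC(C(=O)O)[C@]2(C)CCC[C@](C)(C(=O)OC)[C@H]2C=C | intermediate
21 | ozonide (1,2,4-trioxolane) of the vinyl group of 20 | CC(C)(C)[Si](c1ccccc1)(c1ccccc1)OCCC(C(=O)O)[C@]2(C)CCC[C@](C)(C(=O)OC)[C@H]2C3OCOO3 | intermediate
22 | methyl ent-12-(tert-butyldiphenylsilyloxy)-6-hydroxy-8-oxo-7-oxa-13,14,15,16,17-pentanorlabdan-18-oate (hydroxylactone, ring tautomer of the C6 aldehyde C8 acid) | CC(C)(C)[Si](c1ccccc1)(c1ccccc1)OCCC1C(=O)OC(O)[C@H]2[C@@]1(C)CCC[C@]2(C)C(=O)OC | intermediate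
23 | methyl ent-12-(tert-butyldiphenylsilyloxy)-6-methoxy-8-oxo-7-oxa-13,14,15,16,17-pentanorlabdan-18-oate (trans-fused δ-lactone methyl acetal, 6-OMe equatorial; C9 epimers) | CC(C)(C)[Si](c1ccccc1)(c1ccccc1)OCCC1C(=O)O[C@@H](OC)[C@H]2[C@@]1(C)CCC[C@]2(C)C(=O)OC | intermediate
24 | lithium enolate of lactone 23 (C8–C9 enolate) | CC(C)(C)[Si](c1ccccc1)(c1ccccc1)OCCC1=C([O-])O[C@@H](OC)[C@H]2[C@@]1(C)CCC[C@]2(C)C(=O)OC.[Li+] | intermediate
25 | methyl ent-12-(tert-butyldiphenylsilyloxy)-6-methoxy-8-oxo-7-oxa-13,14,15,16,17-pentanorlabdan-18-oate (C9 side chain equatorial, cis to the C20 methyl; H9 axial) | CC(C)(C)[Si](c1ccccc1)(c1ccccc1)OCC[C@@H]1C(=O)O[C@@H](OC)[C@H]2[C@@]1(C)CCC[C@]2(C)C(=O)OC | intermediate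
26 | methyl ent-12-(tert-butyldiphenylsilyloxy)-6-methoxy-8-methylidene-7-oxa-13,14,15,16,17-pentanorlabdan-18-oate (2-methylidene-tetrahydropyran methyl acetal; the methylidene carbon becomes C7) | CC(C)(C)[Si](c1ccccc1)(c1ccccc1)OCC[C@@H]1C(=C)O[C@@H](OC)[C@H]2[C@@]1(C)CCC[C@]2(C)C(=O)OC | intermediate
27 | ring-opened C6 aldehyde C8 ketone carrying Hg(OCOCF3) on C7 | FC(F)(F)C(=O)O[Hg]CC(=O)[C@@H](CCO[Si](c1ccccc1)(c1ccccc1)C(C)(C)C)[C@]2(C)CCC[C@](C)(C(=O)OC)[C@H]2C=O | intermediate
28 | methyl ent-12-(tert-butyldiphenylsilyloxy)-6α-hydroxy-8-oxo-13,14,15,16,17-pentanorlabdan-18-oate (trans-decalin; 6-OH equatorial, cis to H5; C9 side chain equatorial) | CC(C)(C)[Si](c1ccccc1)(c1ccccc1)OCC[C@@H]1C(=O)C[C@@H](O)[C@H]2[C@@]1(C)CCC[C@]2(C)C(=O)OC | intermediate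
29 | methyl ent-12-(tert-butyldiphenylsilyloxy)-8-oxo-6α-(triethylsilyloxy)-13,14,15,16,17-pentanorlabdan-18-oate | CC(C)(C)[Si](c1ccccc1)(c1ccccc1)OCC[C@@H]1C(=O)C[C@@H](O[Si](CC)(CC)CC)[C@H]2[C@@]1(C)CCC[C@]2(C)C(=O)OC | intermediate
30 | methyl ent-12-(tert-butyldiphenylsilyloxy)-6α-(triethylsilyloxy)-13,14,15,16-tetranorlabd-8(17)-en-18-oate | CC(C)(C)[Si](c1ccccc1)(c1ccccc1)OCC[C@@H]1C(=C)C[C@@H](O[Si](CC)(CC)CC)[C@H]2[C@@]1(C)CCC[C@]2(C)C(=O)OC | intermediate
31 | methyl ent-6α,12-dihydroxy-13,14,15,16-tetranorlabd-8(17)-en-18-oate | OCC[C@@H]1C(=C)C[C@@H](O)[C@H]2[C@@]1(C)CCC[C@]2(C)C(=O)OC | intermediate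
32 | methyl ent-6α-hydroxy-12-oxo-13,14,15,16-tetranorlabd-8(17)-en-18-oate | O=CC[C@@H]1C(=C)C[C@@H](O)[C@H]2[C@@]1(C)CCC[C@]2(C)C(=O)OC | intermediate
33 | 2-(triphenylphosphoranylidene)propanal | CC(C=O)=P(c1ccccc1)(c1ccccc1)c1ccccc1 | starting material
34 | methyl ent-6α-hydroxy-14-oxo-15-norlabda-8(17),12E-dien-18-oate | O=C/C(C)=C/C[C@@H]1C(=C)C[C@@H](O)[C@H]2[C@@]1(C)CCC[C@]2(C)C(=O)OC | intermediate
35 | methyl ent-6α-acetoxy-14-oxo-15-norlabda-8(17),12E-dien-18-oate | O=C/C(C)=C/C[C@@H]1C(=C)C[C@@H](OC(C)=O)[C@H]2[C@@]1(C)CCC[C@]2(C)C(=O)OC | intermediate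
36 | methyltriphenylphosphonium bromide | C[P+](c1ccccc1)(c1ccccc1)c1ccccc1.[Br-] | starting material
37 | methylidenetriphenylphosphorane | C=P(c1ccccc1)(c1ccccc1)c1ccccc1 | intermediate
38 | methyl ent-6α-acetoxylabda-8(17),12E,14-trien-18-oate, CNP0212193.1 (trans-decalin; C19 and C20 methyls cis and axial; CO2Me equatorial; 6-OAc equatorial, cis to H5; C9 side chain equatorial, cis to C20) | C=C/C(C)=C/C[C@@H]1C(=C)C[C@@H](OC(C)=O)[C@H]2[C@@]1(C)CCC[C@]2(C)C(=O)OC | target

**Step count and risks**

Total step count: 22. Longest linear sequence: 22 steps (1 to 38).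

Steps most likely to fail:

Step 15 (key step). The catalyst releases a little trifluoroacetic acid, and plain acid-catalysed hydration of the enol ether without mercuration would stop at a keto aldehyde that does not cyclise in neutral medium; the aldol closure may also be slow against the two axial methyls. The fallback forms the same C6–C7 bond in two stages from 26. Mild acid hydrolysis (PPTS, acetone/H2O, rt) of the enol ether and the acetal should give the methyl ketone aldehyde F1. An amine-catalysed intramolecular aldol (pyrrolidine/AcOH or the matched proline enantiomer, DMSO, rt) through the enamine of the methyl ketone should then close ring B in the same 6-enolexo sense, with the hydroxyl again expected equatorial. This returns to the route at 28.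

Step 10. The radical or the cation behind it may be intercepted as an acetate or rearrange, and conversion of the lead carboxylate may be low, so that little terminal alkene is formed. The fallback sets out from 16. Esterification with N-hydroxypyridine-2-thione (DCC, DMAP cat., CH2Cl2, dark) should give the thiohydroxamate ester F2. Visible-light photolysis with PhSeSePh should give, by radical decarboxylative selenation, the primary phenyl selenide F3. Oxidation (H2O2, THF, 0 °C to rt) and selenoxide syn-elimination should then give the vinyl compound, and the route is rejoined at 17.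

Step 13. Facial selectivity in the protonation may be poor, or O-protonation may be followed by unselective tautomerisation, leaving a mixture at C9. The fallback sets out from 23. Trapping of the enolate with PhSeBr (LDA, THF, −78 °C) should give the α-phenylselanyl lactone F4. Oxidation (H2O2, CH2Cl2, 0 °C) can eliminate only toward C11, because C10 is quaternary, and should give the α-alkylidene lactone F5. Hydrogenation (H2, Pd/C, EtOAc) should deliver hydrogen to C9 from the face opposite the axial C20 methyl, which rejoins the route at 25.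

**Further compounds**

F1 | step 15 | methyl 3-[1-(2-(tert-butyldiphenylsilyloxy)ethyl)-2-oxopropyl]-2-formyl-1,3-dimethylcyclohexane-1-carboxylate (C8 methyl ketone, C6 aldehyde) | CC(=O)[C@@H](CCO[Si](c1ccccc1)(c1ccccc1)C(C)(C)C)[C@]2(C)CCC[C@](C)(C(=O)OC)[C@H]2C=O
F2 | step 10 | 2-thioxopyridin-1(2H)-yl ester of acid 16 | O=C1OCCC1[C@]2(C)CCC[C@](C)(C(=O)OC)[C@H]2CCC(=O)ON3C=CC=CC3=S
F3 | step 10 | methyl 1,3-dimethyl-3-(2-oxooxolan-3-yl)-2-[2-(phenylselanyl)ethyl]cyclohexane-1-carboxylate | O=C1OCCC1[C@]2(C)CCC[C@](C)(C(=O)OC)[C@H]2CC[Se]c3ccccc3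
F4 | step 13 | 9-(phenylselanyl) derivative of lactone 23 | CC(C)(C)[Si](c1ccccc1)(c1ccccc1)OCCC1([Se]c3ccccc3)C(=O)O[C@@H](OC)[C@H]2[C@@]1(C)CCC[C@]2(C)C(=O)OC
F5 | step 13 | 9(11)-alkylidene lactone from F4 (E/Z mixture) | CC(C)(C)[Si](c1ccccc1)(c1ccccc1)OCC=C1C(=O)O[C@@H](OC)[C@H]2[C@@]1(C)CCC[C@]2(C)C(=O)OC
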